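The earlier runs and the new flask were generated by integration for substances that don't exist.

Write the balance of the reagent first: what dissolves from the gas, less what the substrates take. I took the reagent to be the gas once dissolved, capped at 78 mM.

the same everywhere: gas 78 mM (held)
- midnight: left-handed substrate 0.75 M; right-handed substrate 0.75 M; racemization catalyst 3 mM; run made earlier
- flask: left-handed substrate 1.5 M; right-handed substrate 1.5 M; racemization catalyst 3.0 mM; time 1.5 h

- midnight (time / min: left-handed substrate / %, right-handed substrate / %): 2.50: 49.0, 48.3; 5.00: 47.2, 46.2; 6.00: 45.6, 45.6; 10.0: 43.8, 43.7

(each reading ± 0.5 percentage points)

- reagent is single-handed; left-handed substrate and right-handed substrate are mirror images of each other, charged as a racemate, each of them at the stated concentration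
- at the start none of the gas is in solution
- an excess is below zero if the other one leads
- the handed part of reagent does not stay in what it makes, so the products of the two hands are mirror images too

- part of the left-handed substrate and right-handed substrate charged together that has reacted at 1.5 h
- excess of left-handed product over right-handed product in the product at 1.5 h
- excess of right-handed substrate over left-handed substrate among what is left of the two at 1.5 h

Could one saturated solution of reagent have paid for the midnight run? No: by 10.0 min that run had lost 0.188 M of substrate, which is 2.41 times what its solution could hold, so, counting one reagent per substrate, the gas feed must have replaced the reagent as it went.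

Did that feed set the pace? The midnight readings gave a use of 0.0196 M min⁻¹ and a lag of 0.434 min, rough given a scatter of 0.5 percentage points. From these readings I estimated the feed at about 0.180 M min⁻¹. With twice the substrate charge, I reckoned the flask to ask 0.0392 M min⁻¹ at first, still less than that estimate.

So I held the reagent near saturation and treated the substrate pair as pseudo-first-order, with a loss constant, the logarithm of charged over remaining per unit time, of 0.0134 min⁻¹. For the flask this gave me a reacted part of the substrates, c, of 69.9%. The two substrates of the midnight run differed by 0.1 points in the last reading, within the scatter, so I expected a small excess of substrate, eS, and could read no excess of product, eP.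

The forecast gave c 65%, eP −3% and eS −1%, noting that “if racemization is fast, it hides any selectivity”.

The flask gave c 68.4%, eP 81.7% and eS 0.613%.

    reagent + left-handed substrate → left-handed product (k = 0.00530 M⁻¹ s⁻¹)
    2 racemization catalyst → spent catalyst (k = 0.0960 M⁻¹ s⁻¹)
    reagent + right-handed substrate → right-handed product (k = 5.30 × 10⁻⁴ M⁻¹ s⁻¹)
    2 reagent → homo dimer (k = 0.00110 M⁻¹ s⁻¹)
    left-handed substrate + racemization catalyst ⇌ right-handed substrate + racemization catalyst, rate k5*[racemization catalyst]*[left-handed substrate] forward; the back reaction follows from the equilibrium constant (k = 20.0 M⁻¹ s⁻¹)
    gas ⇌ reagent, rate k6*(csat - [reagent]) (kL = 0.0870 s⁻¹)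

The flask's conversion corresponds to a loss constant of 0.0128 min⁻¹, beside my 0.0134 min⁻¹, but its eP stood 85 points above the forecast. At 0.541 h in the flask, left-handed substrate went to product at 0.014 of its forward racemization rate, while reagent consumed it 9.9 times as fast as right-handed substrate. For a neighbouring flask with 0.0012 M racemization catalyst, 0.0134 min⁻¹ again gives 69.9%; that flask computes to c 68.3%, eP 81.6% and eS 0.837%.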